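**Retrosynthetic overview**
- The strategy rests on C2 of ring C: it carries O1 and ring B (acetal oxidation level) and is bonded to C3, the α-carbon of the C4 ketone. C2–C3 is therefore disconnected to an aryl oxocarbenium ion at C2 and the enol C3=C4, both stored in one 2-aryl-4-methylene-4H-1,3-benzodioxine (Petasis–Ferrier retron).
- The enol acetal comes from carbonyl methylenation of a 1,3-benzodioxin-4-one, which is the acetal of 3,4-bis(silyloxy)benzaldehyde with a 3-substituted 2,4-dihydroxybenzoic acid. Both ring oxygens are thus already on ring A.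
- The acid comes from resorcinol: C2 lithiation of the bis-MOM ether and SN2 allylation, MOM removal, then Kolbe–Schmitt carboxylation at C4. The Z side chain comes from 4-methyl-2(5H)-furanone, whose ring fixes the geometry and whose opening at the acid level tells the two oxygens apart (the 3-methyl isomer would put the methyl on the wrong alkene carbon).
- Ring order: rings A and B are bought as arenes; the 1,3-dioxine ring is closed as a temporary ring (step 10); ring C is closed in the rearrangement (step 12); global desilylation ends the route.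

Key step: step 12

Remark: the sense of induction of the chiral acid cannot be predicted with confidence, so in step 12 the catalyst antipode that gives the (2S) product is the one to use. TBS = tert-butyldimethylsilyl, MOM = methoxymethyl, TMS = trimethylsilyl.

**Route**

Step 1
Reactants: 1 4-methylfuran-2(5H)-one
Product: 4 (Z)-4-(TBS-oxy)-3-methylbut-2-enoic acid, via potassium (Z)-4-hydroxy-3-methylbut-2-enoate 2 (not isolated), via bis-silyl derivative 3 (not isolated)
Conditions: KOH (1.0 equiv), H2O, 0 °C → rt, evaporate; TBSCl (2.5 equiv), imidazole, DMF, 0 °C → rt; then THF/H2O/AcOH, rt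
Reagents that add atoms: potassium hydroxide [K+].[OH-]; tert-butyldimethylsilyl chloride CC(C)(C)[Si](C)(C)Cl
Why: Lactone saponification, silylation of the hydroxy carboxylate salt and selective hydrolysis of the labile silyl ester should give the acid; the ring of 1 fixes the Z geometry, and the carbonyl carbon is marked as the future benzylic carbon.

Step 2
Reactants: 4 (Z)-4-(TBS-oxy)-3-methylbut-2-enoic acid
Product: 5 (Z)-4-(TBS-oxy)-3-methylbut-2-en-1-ol
Conditions: LiAlH4 (1.5 equiv), Et2O, 0 °C; Na2SO4·10H2O quench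
Reagents that add atoms: none
Why: LiAlH4 reduces the conjugated acid in a 1,2 sense to the allylic alcohol and should leave the trisubstituted alkene and the silyl ether alone at 0 °C.

Step 3
Reactants: 5 (Z)-4-(TBS-oxy)-3-methylbut-2-en-1-ol
Product: 6 (Z)-1-bromo-4-(TBS-oxy)-3-methylbut-2-ene
Conditions: CBr4, PPh3, CH2Cl2, −20 → 0 °C; used at once
Reagents that add atoms: carbon tetrabromide BrC(Br)(Br)Br
Why: Appel bromination displaces the alkoxyphosphonium ion of the primary allylic alcohol by SN2 under neutral conditions, which should keep the Z geometry and the silyl ether.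

Step 4
Reactants: 7 resorcinol
Product: 8 1,3-bis(methoxymethoxy)benzene
Conditions: NaH (2.4 equiv), DMF, 0 °C; MOMCl (2.4 equiv), 0 °C → rt
Reagents that add atoms: chloromethyl methyl ether COCCl
Why: Williamson etherification of both phenoxides gives the bis-MOM ether, whose two acetal oxygens direct lithiation to the carbon between them.

Step 5
Reactants: 8 1,3-bis(methoxymethoxy)benzene; 6 (Z)-1-bromo-4-(TBS-oxy)-3-methylbut-2-ene
Product: 10 2-[(Z)-4-(TBS-oxy)-3-methylbut-2-enyl]-1,3-bis(methoxymethoxy)benzene, via aryllithium 9 (not isolated)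
Conditions: n-BuLi (1.1 equiv), THF, 0 °C → rt; CuBr·SMe2 (10 mol %), −78 °C; then 6, −78 → 0 °C
Reagents that add atoms: none
Why: Directed ortho-metalation occurs at C2 between the two OMOM groups, and the aryl nucleophile, after transmetalation to copper, displaces the primary allylic bromide in an SN2 sense because the fully substituted γ-carbon is hindered, so the Z alkene should be carried over.

Step 6
Reactants: 10 2-[(Z)-4-(TBS-oxy)-3-methylbut-2-enyl]-1,3-bis(methoxymethoxy)benzene
Product: 11 2-[(Z)-4-hydroxy-3-methylbut-2-enyl]benzene-1,3-diol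
Conditions: HCl (1.25 M in MeOH), rt; NaHCO3 quench
Reagents that add atoms: none
Why: Acid-catalysed acetal exchange with methanol removes both MOM groups and the silyl ether in one operation; the alkene carries an inductively deactivating oxygenated carbon and is slow to protonate, so cyclisation to a chroman should not compete at room temperature.

Step 7
Reactants: 11 2-[(Z)-4-hydroxy-3-methylbut-2-enyl]benzene-1,3-diol
Product: 12 2,4-dihydroxy-3-[(Z)-4-hydroxy-3-methylbut-2-enyl]benzoic acid
Conditions: KHCO3 (6 equiv), CO2 (5 bar), H2O, 100 °C; then HCl (1 M) to pH 2, 0 °C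
Reagents that add atoms: carbon dioxide O=C=O; potassium hydrogen carbonate [K+].OC([O-])=O
Why: Kolbe–Schmitt carboxylation of the resorcinol phenoxide takes place ortho to one hydroxyl and para to the other; C2 is blocked and C4 and C6 are equivalent, so a single 2,4-dihydroxybenzoic acid should result.

Step 8
Reactants: 12 2,4-dihydroxy-3-[(Z)-4-hydroxy-3-methylbut-2-enyl]benzoic acid
Product: 14 4-(TBS-oxy)-2-hydroxy-3-[(Z)-4-(TBS-oxy)-3-methylbut-2-enyl]benzoic acid, via silyl ester 13 (not isolated)
Conditions: TBSCl (3.5 equiv), imidazole, DMF, rt; then THF/H2O/AcOH, rt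
Reagents that add atoms: tert-butyldimethylsilyl chloride CC(C)(C)[Si](C)(C)Cl
Why: Silylation covers the carboxyl, the unhindered 4-OH and the primary alcohol while the 2-OH, hydrogen-bonded to the carbonyl and flanked by two substituents, should stay free, and mild aqueous acid then hydrolyses the silyl ester alone.

Step 9
Reactants: 15 3,4-dihydroxybenzaldehyde
Product: 16 3,4-bis(TBS-oxy)benzaldehyde
Conditions: TBSCl (2.4 equiv), imidazole, DMF, rt
Reagents that add atoms: tert-butyldimethylsilyl chloride CC(C)(C)[Si](C)(C)Cl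
Why: Standard silylation of both catechol hydroxyls with a silyl chloride and imidazole.

Step 10
Reactants: 14 4-(TBS-oxy)-2-hydroxy-3-[(Z)-4-(TBS-oxy)-3-methylbut-2-enyl]benzoic acid; 16 3,4-bis(TBS-oxy)benzaldehyde
Product: 18 racemic 2-[3,4-bis(TBS-oxy)phenyl]-7-(TBS-oxy)-8-[(Z)-4-(TBS-oxy)-3-methylbut-2-enyl]-4H-1,3-benzodioxin-4-one, via bis-trimethylsilyl derivative 17 (not isolated)
Conditions: (Me3Si)2NH, CH2Cl2, rt, evaporate; 16 (1.1 equiv), TMSOTf (10 mol %), CH2Cl2, −78 °C; pyridine quench
Reagents that add atoms: none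
Why: Silyl-transfer acetalisation of the Noyori type, as used to make 1,3-dioxan-4-ones from silylated β-hydroxy acids: TMSOTf activates the aldehyde, the silyl ester and the aryl silyl ether add in turn and hexamethyldisiloxane is expelled; the acetal carbon forms racemic, which is of no consequence.

Step 11
Reactants: 18 racemic benzodioxinone
Product: 19 racemic 2-[3,4-bis(TBS-oxy)phenyl]-7-(TBS-oxy)-8-[(Z)-4-(TBS-oxy)-3-methylbut-2-enyl]-4-methylene-4H-1,3-benzodioxine
Conditions: Cp2TiMe2 (2.5 equiv), toluene, 65 °C, dark; filtration through basic alumina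
Reagents that add atoms: dimethyltitanocene C[Ti](C)(C1C=CC=C1)C1C=CC=C1
Why: Petasis methylenation: on heating the reagent loses methane to give Cp2Ti=CH2, which converts the lactone carbonyl into the exocyclic enol ether through an oxatitanacyclobutane under non-acidic conditions that should leave the acetal and the silyl ethers intact.

Step 12
Reactants: 19 racemic 4-methylene-4H-1,3-benzodioxine
Product: 20 (2S)-2-[3,4-bis(TBS-oxy)phenyl]-7-(TBS-oxy)-8-[(Z)-4-(TBS-oxy)-3-methylbut-2-enyl]chroman-4-one
Conditions: chiral imidodiphosphorimidate Brønsted acid (N-triflyl, built on two 3,3'-diaryl-BINOL units; 5 mol %; enantiomer chosen for the 2S configuration of 20), 5 Å MS, toluene, −60 °C; Et3N quench at −60 °C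
Reagents that add atoms: none
Why: Proposed new method: the chiral acid protonates the enol-ether oxygen O3, the C2–O3 bond ionises to an oxocarbenium ion at C2 that is stabilised by O1 and by the para-silyloxy group of ring B and stays tethered through ring A to the enol of the aryl ketone, and the enol carbon C3 then attacks C2 and the proton returns to the catalyst. This is a Brønsted-acid, enantioselective version of the Petasis–Ferrier rearrangement of 4-methylene-1,3-dioxanes promoted by Me2AlCl; its nearest enantioselective relatives are the chiral phosphoric acid-catalysed aza-Petasis–Ferrier rearrangement of hemiaminal vinyl ethers and imidodiphosphorimidate-catalysed additions to oxocarbenium ions. Ring C closes in a 6-(enolendo)-endo-trig mode, as in the parent rearrangement. The new stereocenter C2 is set by the confined chiral counteranion, which holds the planar oxocarbenium–enol pair and leaves one face of C2 open; the racemic acetal centre of 19 is erased on ionisation, so the process is enantioconvergent. The step needs ionisation of this one acetal only (secured by the absence of any other acetal, all hydroxyls being silyl ethers, and by the cation-stabilising ring B) and C–C rather than C–O recombination (O-recombination merely regenerates 19, whereas C–C bond formation is irreversible). C-protonation of the enol ether is not a dead end, because loss of the C2–O3 bond from that cation and re-enolisation of the methyl ketone lead to the same tethered ion.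

Step 13
Reactants: 20 (2S)-tetrakis-TBS flavanone
Product: 21 (2S)-2-(3,4-dihydroxyphenyl)-7-hydroxy-8-[(Z)-4-hydroxy-3-methylbut-2-enyl]chroman-4-one
Conditions: HF·pyridine, pyridine/THF, 0 °C → rt
Reagents that add atoms: none
Why: Fluoride-driven cleavage of the four Si–O bonds under buffered, weakly acidic conditions avoids the base-induced ring opening to the chalcone that would racemise C2, and should leave the Z allylic alcohol untouched.

**Compound list**

1 | 4-methylfuran-2(5H)-one | CC1=CC(=O)OC1 | starting material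
2 | potassium (Z)-4-hydroxy-3-methylbut-2-enoate | [K+].[O-]C(=O)/C=C(/C)CO | intermediate
3 | tert-butyldimethylsilyl (Z)-4-(TBS-oxy)-3-methylbut-2-enoate | CC(C)(C)[Si](C)(C)OC(=O)/C=C(/C)CO[Si](C)(C)C(C)(C)C | intermediate
4 | (Z)-4-(TBS-oxy)-3-methylbut-2-enoic acid | OC(=O)/C=C(/C)CO[Si](C)(C)C(C)(C)C | intermediate
5 | (Z)-4-(TBS-oxy)-3-methylbut-2-en-1-ol | OC/C=C(/C)CO[Si](C)(C)C(C)(C)C | intermediate
6 | (Z)-1-bromo-4-(TBS-oxy)-3-methylbut-2-ene | BrC/C=C(/C)CO[Si](C)(C)C(C)(C)C | intermediate
7 | resorcinol | Oc1cccc(O)c1 | starting material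
8 | 1,3-bis(methoxymethoxy)benzene | COCOc1cccc(OCOC)c1 | intermediate
9 | 2-lithio-1,3-bis(methoxymethoxy)benzene | [Li]c1c(OCOC)cccc1OCOC | intermediate
10 | 2-[(Z)-4-(TBS-oxy)-3-methylbut-2-enyl]-1,3-bis(methoxymethoxy)benzene | COCOc1cccc(OCOC)c1C/C=C(/C)CO[Si](C)(C)C(C)(C)C | intermediate
11 | 2-[(Z)-4-hydroxy-3-methylbut-2-enyl]benzene-1,3-diol | Oc1cccc(O)c1C/C=C(/C)CO | intermediate
12 | 2,4-dihydroxy-3-[(Z)-4-hydroxy-3-methylbut-2-enyl]benzoic acid | OC(=O)c1ccc(O)c(C/C=C(/C)CO)c1O | intermediate
13 | tert-butyldimethylsilyl 4-(TBS-oxy)-2-hydroxy-3-[(Z)-4-(TBS-oxy)-3-methylbut-2-enyl]benzoate | CC(C)(C)[Si](C)(C)OC(=O)c1ccc(O[Si](C)(C)C(C)(C)C)c(C/C=C(/C)CO[Si](C)(C)C(C)(C)C)c1O | intermediate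
14 | 4-(TBS-oxy)-2-hydroxy-3-[(Z)-4-(TBS-oxy)-3-methylbut-2-enyl]benzoic acid | OC(=O)c1ccc(O[Si](C)(C)C(C)(C)C)c(C/C=C(/C)CO[Si](C)(C)C(C)(C)C)c1O | intermediate
15 | 3,4-dihydroxybenzaldehyde | O=Cc1ccc(O)c(O)c1 | starting material
16 | 3,4-bis(TBS-oxy)benzaldehyde | O=Cc1ccc(O[Si](C)(C)C(C)(C)C)c(O[Si](C)(C)C(C)(C)C)c1 | intermediate
17 | trimethylsilyl 4-(TBS-oxy)-3-[(Z)-4-(TBS-oxy)-3-methylbut-2-enyl]-2-(trimethylsilyloxy)benzoate | C[Si](C)(C)OC(=O)c1ccc(O[Si](C)(C)C(C)(C)C)c(C/C=C(/C)CO[Si](C)(C)C(C)(C)C)c1O[Si](C)(C)C | intermediate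
18 | racemic 2-[3,4-bis(TBS-oxy)phenyl]-7-(TBS-oxy)-8-[(Z)-4-(TBS-oxy)-3-methylbut-2-enyl]-4H-1,3-benzodioxin-4-one | O=C1OC(c2ccc(O[Si](C)(C)C(C)(C)C)c(O[Si](C)(C)C(C)(C)C)c2)Oc2c1ccc(O[Si](C)(C)C(C)(C)C)c2C/C=C(/C)CO[Si](C)(C)C(C)(C)C | intermediate
19 | racemic 2-[3,4-bis(TBS-oxy)phenyl]-7-(TBS-oxy)-8-[(Z)-4-(TBS-oxy)-3-methylbut-2-enyl]-4-methylene-4H-1,3-benzodioxine | C=C1OC(c2ccc(O[Si](C)(C)C(C)(C)C)c(O[Si](C)(C)C(C)(C)C)c2)Oc2c1ccc(O[Si](C)(C)C(C)(C)C)c2C/C=C(/C)CO[Si](C)(C)C(C)(C)C | intermediate
20 | (2S)-2-[3,4-bis(TBS-oxy)phenyl]-7-(TBS-oxy)-8-[(Z)-4-(TBS-oxy)-3-methylbut-2-enyl]chroman-4-one | C/C(=C/Cc1c(O[Si](C)(C)C(C)(C)C)ccc2c1O[C@H](c1ccc(O[Si](C)(C)C(C)(C)C)c(O[Si](C)(C)C(C)(C)C)c1)CC2=O)CO[Si](C)(C)C(C)(C)C | intermediate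
21 | (2S)-2-(3,4-dihydroxyphenyl)-7-hydroxy-8-[(Z)-4-hydroxy-3-methylbut-2-enyl]chroman-4-one | C/C(=C/Cc1c(O)ccc2c1O[C@H](c1ccc(O)c(O)c1)CC2=O)CO | target

**Step count**

Total step count: 13. Longest linear sequence: 11 steps (steps 1, 2, 3, 5, 6, 7, 8, 10, 11, 12, 13).

**Steps most likely to fail**

Step 12 (proposed method). The tethered oxocarbenium–enol intermediate may close without control by the counteranion, through adventitious acid or thermal ionisation. Traces of water may hydrolyse the enol ether to the o-hydroxyacetophenone and aldehyde 16. The acid may also ionise the C2–O1 bond of 20 after it has formed and so erode its enantiomeric purity. A racemic reference run with Me2AlCl (CH2Cl2, −78 °C) would show first whether the benzo-fused rearrangement is viable at all. The fallback uses known chemistry and sets out from acid 14. Addition of MeLi (excess, THF, 0 °C) to the lithium carboxylate would give 1-[4-(TBS-oxy)-2-hydroxy-3-[(Z)-4-(TBS-oxy)-3-methylbut-2-enyl]phenyl]ethanone F1. Condensation with N,N-dimethylformamide dimethyl acetal (toluene, 90 °C) would give the enaminone (E)-3-(dimethylamino)-1-[4-(TBS-oxy)-2-hydroxy-3-[(Z)-4-(TBS-oxy)-3-methylbut-2-enyl]phenyl]prop-2-en-1-one F2. Acid-promoted cyclisation (TsOH cat., toluene, 60 °C) with loss of dimethylamine would give 7-(TBS-oxy)-8-[(Z)-4-(TBS-oxy)-3-methylbut-2-enyl]-4H-chromen-4-one F3. In parallel, 4-bromocatechol would be silylated (TBSCl, imidazole) to 4-bromo-1,2-bis(TBS-oxy)benzene F4 and converted by Br/Li exchange (n-BuLi, −78 °C) and B(OiPr)3 into [3,4-bis(TBS-oxy)phenyl]boronic acid F5. Enantioselective conjugate addition of F5 to F3 with Pd(OCOCF3)2 and a chiral pyridine–oxazoline ligand (t-BuPyOX, the antipode that gives 2S; NH4PF6, H2O, 1,2-dichloroethane, 60 °C) returns to the route at 20.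

Step 5. The copper-mediated coupling may proceed in part by attack at the γ-carbon, the Z alkene may isomerise through an allylcopper intermediate, or the hindered di-ortho-substituted aryl nucleophile may react sluggishly and eliminate the bromide instead. The fallback sets out from 8 and builds the Z alkene on the arene. Lithiation as above and trapping with allyl bromide would give 2-allyl-1,3-bis(methoxymethoxy)benzene F6. Oxidative cleavage (OsO4 cat., NaIO4, 2,6-lutidine, dioxane/H2O) would give [2,6-bis(methoxymethoxy)phenyl]acetaldehyde F7. Still–Gennari olefination with ethyl 2-[bis(2,2,2-trifluoroethoxy)phosphoryl]propanoate (KN(SiMe3)2, 18-crown-6, THF, −78 °C) would give ethyl (Z)-4-[2,6-bis(methoxymethoxy)phenyl]-2-methylbut-2-enoate F8. Reduction with i-Bu2AlH (CH2Cl2, −78 °C) would give (Z)-4-[2,6-bis(methoxymethoxy)phenyl]-2-methylbut-2-en-1-ol F9. Methanolic HCl as in step 6 then returns to the route at 11.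

Step 7. The carboxylation may stop short because it is reversible in hot aqueous bicarbonate (decarboxylation of the β-resorcylic acid), and the hydroxylated side chain may degrade or cyclise onto the phenol during the hot reaction or the acidic work-up. The fallback sets out from 10 and replaces electrophilic carboxylation by directed lithiation. s-BuLi/TMEDA (THF, −78 °C) metalates ortho to an OMOM group and dry CO2 would give 2,4-bis(methoxymethoxy)-3-[(Z)-4-(TBS-oxy)-3-methylbut-2-enyl]benzoic acid F10. Aqueous HCl in THF (40 °C) removes both MOM groups and the silyl ether and returns to the route at 12.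

**Further compounds**

F1 | step 12 | 1-[4-(TBS-oxy)-2-hydroxy-3-[(Z)-4-(TBS-oxy)-3-methylbut-2-enyl]phenyl]ethanone | CC(=O)c1ccc(O[Si](C)(C)C(C)(C)C)c(C/C=C(/C)CO[Si](C)(C)C(C)(C)C)c1O
F2 | step 12 | (E)-3-(dimethylamino)-1-[4-(TBS-oxy)-2-hydroxy-3-[(Z)-4-(TBS-oxy)-3-methylbut-2-enyl]phenyl]prop-2-en-1-one | CN(C)/C=C/C(=O)c1ccc(O[Si](C)(C)C(C)(C)C)c(C/C=C(/C)CO[Si](C)(C)C(C)(C)C)c1O
F3 | step 12 | 7-(TBS-oxy)-8-[(Z)-4-(TBS-oxy)-3-methylbut-2-enyl]-4H-chromen-4-one | O=c1ccoc2c1ccc(O[Si](C)(C)C(C)(C)C)c2C/C=C(/C)CO[Si](C)(C)C(C)(C)C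
F4 | step 12 | 4-bromo-1,2-bis(TBS-oxy)benzene | Brc1ccc(O[Si](C)(C)C(C)(C)C)c(O[Si](C)(C)C(C)(C)C)c1
F5 | step 12 | [3,4-bis(TBS-oxy)phenyl]boronic acid | OB(O)c1ccc(O[Si](C)(C)C(C)(C)C)c(O[Si](C)(C)C(C)(C)C)c1
F6 | step 5 | 2-allyl-1,3-bis(methoxymethoxy)benzene | C=CCc1c(OCOC)cccc1OCOC
F7 | step 5 | [2,6-bis(methoxymethoxy)phenyl]acetaldehyde | O=CCc1c(OCOC)cccc1OCOC
F8 | step 5 | ethyl (Z)-4-[2,6-bis(methoxymethoxy)phenyl]-2-methylbut-2-enoate | CCOC(=O)/C(C)=C\Cc1c(OCOC)cccc1OCOC
F9 | step 5 | (Z)-4-[2,6-bis(methoxymethoxy)phenyl]-2-methylbut-2-en-1-ol | OC/C(C)=C\Cc1c(OCOC)cccc1OCOC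
F10 | step 7 | 2,4-bis(methoxymethoxy)-3-[(Z)-4-(TBS-oxy)-3-methylbut-2-enyl]benzoic acid | COCOc1ccc(C(=O)O)c(OCOC)c1C/C=C(/C)CO[Si](C)(C)C(C)(C)C
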